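**Retrosynthetic overview**

1. The target (23) is the 6β-isovalerate of labda-8,13E-diene-6β,7α,15-triol. The ester is put on the hindered axial O6 last. The trans-diaxial 6β,7α-diol comes from a 6-oxo-Δ7 enone by deconjugative α-hydroxylation at C7 and 7-OH-directed reduction of C6=O.
2. C6=O, C17 and the C7=C8 bond come from MeLi addition to a C8 enone followed by oxidative 1,3-transposition. The C11–C16 chain is alkylated onto C9 of that enone.
3. Key disconnection: ring A is cut at C1–C10 and C3–C4, giving (1R,5R)-verbenone and a three-carbon allenylstannane. Forward, C1–C10 forms by conjugate propargylation and C3–C4 by strain-release opening of the cyclobutane with cation–alkyne closure, in one flask.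
4. Enabling feature: the quaternary C10 (C20 methyl) and the gem-dimethyl C4 (C18, C19) flank C5–H. Together with ring-B atoms C5–C10 they form the pinane skeleton, in which C4 is also bonded to C7 (cyclobutane C4–C5–C6–C7). C10 is thus an enone β-carbon and C4 a latent tertiary cation.
5. Ring order: ring B is the six-membered ring C5–C10 of verbenone; ring A closes in step 1. C5 comes from the chiral pool, C10 from the bicyclic facial bias, C6 and C7 from the rigid trans-decalin.

Key step: step 1

Remark: labdane numbering is used for all intermediates; the transient stereocentres at C9 (15–17) and C8 (16) are erased in steps 9 and 10 and are left undefined.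

**Route**

Step 1
Reactants: 1 (1R,5R)-(+)-verbenone; 2 tributyl(propa-1,2-dien-1-yl)stannane
Product: 6 (4aR,8aS)-7-chloro-5,5,8a-trimethyl-3,4,4a,5,8,8a-hexahydronaphthalen-2(1H)-one, via titanium enolate 3 (not isolated), via propargyl ketone 4 (not isolated), via tertiary chloride 5 (not isolated)
Conditions: TiCl4 (3 equiv), CH2Cl2, −78 °C; then i-PrOH (1 equiv), −78 → 0 °C; H2O
Reagents that add atoms: titanium tetrachloride, Cl[Ti](Cl)(Cl)Cl
Why: Proposed new method: TiCl4 activates the enone and the allenylstannane attacks C10 through its CH2 terminus (SE2′ conjugate propargylation of Hosomi–Sakurai type; closest known reaction: TiCl4-mediated conjugate propargylation of enones by allenylstannanes), forming C1–C10 on the face opposite the gem-dimethyl bridge and giving titanium enolate 3. i-PrOH then protonates 3 to ketone 4, whose TiCl4 complex should undergo the strain-releasing heterolysis of the cyclobutane bond C4–C7 known for Lewis-acid-treated pinanones, the only cleavage that leaves a tertiary cation at C4 (resting as chloride 5) and a titanium enolate at C7–C8. The C4 cation is captured by the terminal alkyne carbon C3 in a 6-endo-dig cation–alkyne closure of ring A, and the endocyclic vinyl cation at C2 is quenched by chloride, as in alkyne Prins cyclisations that give vinyl chlorides. C10 is the only new stereocentre and is controlled by the bicyclic scaffold (attack anti to the C4 bridge), which places C1 trans to C4 across C5–C10, so the decalin can only close trans; C5 comes unchanged from 1. The step needs 1,4- over 1,2-addition, bond formation at C10 before ring opening, and 6-endo over 5-exo closure; the hindered carbonyl at −78 °C, the delayed proton source (the enolate cannot fragment) and the inaccessibility of a primary vinyl cation should secure these.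

Step 2
Reactants: 6 (4aR,8aS)-7-chloro-5,5,8a-trimethyl-3,4,4a,5,8,8a-hexahydronaphthalen-2(1H)-one
Product: 7 (4aS,8aR)-5,5,8a-trimethyloctahydronaphthalen-2(1H)-one
Conditions: H2 (4 atm), 10% Pd/C, Et3N, MeOH, 23 °C
Reagents that add atoms: none
Why: Palladium-catalysed hydrogenolysis of the vinylic C–Cl bond followed by hydrogenation of the C2=C3 alkene should give the saturated ring A without touching the ketone or creating a stereocentre (catalytic hydrodechlorination and hydrogenation).

Step 3
Reactants: 7 (4aS,8aR)-5,5,8a-trimethyloctahydronaphthalen-2(1H)-one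
Product: 8 (4aS,8aR)-5,5,8a-trimethyl-4a,5,6,7,8,8a-hexahydronaphthalen-2(1H)-one
Conditions: IBX (2 equiv), DMSO–fluorobenzene, 70 °C
Reagents that add atoms: none
Why: IBX α,β-dehydrogenation of the ketone can only run towards C7–C6 because C10 is quaternary, so the C6=C7 enone should form regiospecifically.

Step 4
Reactants: 9 4-bromobut-1-yne
Product: 11 (2E)-5-bromo-3-methylpent-2-en-1-ol, via alkenylalane 10 (not isolated)
Conditions: Me3Al (2 equiv), Cp2ZrCl2 (0.2 equiv), CH2Cl2, 0 → 23 °C; then (CH2O)n, THF, 23 °C; H2O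
Reagents that add atoms: trimethylaluminium, C[Al](C)C; paraformaldehyde (as formaldehyde), C=O
Why: Zirconium-catalysed Negishi carboalumination adds methyl and aluminium syn across the alkyne with methyl on the internal carbon, and hydroxymethylation of the alkenylalane with retention should give the E-allylic alcohol.

Step 5
Reactants: 11 (2E)-5-bromo-3-methylpent-2-en-1-ol
Product: 12 {[(2E)-5-bromo-3-methylpent-2-en-1-yl]oxy}(tert-butyl)dimethylsilane
Conditions: t-BuMe2SiCl, imidazole, CH2Cl2, 0 → 23 °C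
Reagents that add atoms: tert-butyl(chloro)dimethylsilane, CC(C)(C)[Si](C)(C)Cl
Why: Routine silyl ether formation protects the primary allylic alcohol for the base and organolithium steps that follow.

Step 6
Reactants: 12 {[(2E)-5-bromo-3-methylpent-2-en-1-yl]oxy}(tert-butyl)dimethylsilane
Product: 13 tert-butyl{[(2E)-5-iodo-3-methylpent-2-en-1-yl]oxy}dimethylsilane
Conditions: NaI, acetone, 56 °C
Reagents that add atoms: sodium iodide, [Na+].[I-]
Why: Finkelstein halide exchange, driven by precipitation of NaBr, should give the more reactive primary iodide.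

Step 7
Reactants: 8 (4aS,8aR)-5,5,8a-trimethyl-4a,5,6,7,8,8a-hexahydronaphthalen-2(1H)-one; 13 tert-butyl{[(2E)-5-iodo-3-methylpent-2-en-1-yl]oxy}dimethylsilane
Product: 15 15-[(tert-butyldimethylsilyl)oxy]-17-norlabda-6,13E-dien-8-one (C9 epimers), via lithium dienolate 14 (not isolated)
Conditions: LiN(iPr)2, THF, −78 °C; then DMPU, 13, −78 → −20 °C
Reagents that add atoms: none
Why: Kinetic deprotonation of the enone occurs at its only α′ position (C9), and SN2 alkylation of the cross-conjugated lithium dienolate by the primary iodide (enolate alkylation) should attach C11; the new C9 centre becomes sp2 in step 10.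

Step 8
Reactants: 15 15-[(tert-butyldimethylsilyl)oxy]-17-norlabda-6,13E-dien-8-one
Product: 16 15-[(tert-butyldimethylsilyl)oxy]labda-6,13E-dien-8-ol (C8 and C9 epimers, 8β-hydroxy expected to predominate)
Conditions: MeLi, Et2O, −78 → 0 °C; H2O
Reagents that add atoms: methyllithium, [Li]C
Why: 1,2-Addition of methyllithium to the enone carbonyl installs C17, expected from the α-face opposite the axial C20 methyl; the C8 centre is erased in step 9.

Step 9
Reactants: 16 15-[(tert-butyldimethylsilyl)oxy]labda-6,13E-dien-8-ol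
Product: 17 15-[(tert-butyldimethylsilyl)oxy]labda-7,13E-dien-6-one (C9 epimers)
Conditions: pyridinium chlorochromate [C5H5NH][CrO3Cl] (3 equiv), NaOAc, CH2Cl2, 23 °C
Reagents that add atoms: pyridinium chlorochromate, [O-][Cr](=O)(=O)Cl.c1cc[nH+]cc1
Why: In the Babler–Dauben oxidative transposition the chromate ester of the tertiary allylic alcohol shifts [3,3] to C6 and is oxidised, which moves oxygen to C6 and the alkene to C7=C8.

Step 10
Reactants: 17 15-[(tert-butyldimethylsilyl)oxy]labda-7,13E-dien-6-one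
Product: 19 15-[(tert-butyldimethylsilyl)oxy]-7α-hydroxylabda-8,13E-dien-6-one, via potassium dienolate 18 (not isolated)
Conditions: KN(SiMe3)2 (0.95 equiv), THF, −78 → 0 °C; then −78 °C, 2-(phenylsulfonyl)-3-phenyloxaziridine; AcOH
Reagents that add atoms: 2-(phenylsulfonyl)-3-phenyloxaziridine, O=S(=O)(c1ccccc1)N1OC1c1ccccc1
Why: Equilibration under slight base deficiency should give the through-conjugated endocyclic dienolate by loss of H9 (the γ-deprotonation mode of 3-alkylcyclohexenones), and the oxaziridine hydroxylates its α-carbon C7 from the α-face, opposite the axial C19 and C20 methyls (deconjugative Davis α-hydroxylation), fixing C7 and the C8=C9 alkene.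

Step 11
Reactants: 19 15-[(tert-butyldimethylsilyl)oxy]-7α-hydroxylabda-8,13E-dien-6-one
Product: 20 15-[(tert-butyldimethylsilyl)oxy]labda-8,13E-diene-6β,7α-diol
Conditions: Me4NBH(OAc)3 (5 equiv), MeCN–AcOH (1:1), −20 °C
Reagents that add atoms: none
Why: In this hydroxyl-directed Saksena–Evans reduction the borohydride bound to the 7α-oxygen delivers hydride to the α-face of C6, which is also the face free of the syn-axial C19 and C20 methyls, so the 6β-alcohol trans to O7 should result.

Step 12
Reactants: 20 15-[(tert-butyldimethylsilyl)oxy]labda-8,13E-diene-6β,7α-diol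
Product: 21 15-[(tert-butyldimethylsilyl)oxy]-7α-[(triethylsilyl)oxy]labda-8,13E-dien-6β-ol
Conditions: Et3SiCl (1.1 equiv), imidazole, CH2Cl2, 0 °C
Reagents that add atoms: chlorotriethylsilane, CC[Si](Cl)(CC)CC
Why: Silyl ether formation should be selective for the allylic 7α-hydroxyl because the axial 6β-hydroxyl is shielded by the syn-axial C19 and C20 methyls.

Step 13
Reactants: 21 15-[(tert-butyldimethylsilyl)oxy]-7α-[(triethylsilyl)oxy]labda-8,13E-dien-6β-ol
Product: 22 15-[(tert-butyldimethylsilyl)oxy]-7α-[(triethylsilyl)oxy]labda-8,13E-dien-6β-yl 3-methylbutanoate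
Conditions: 3-methylbutanoyl chloride (3 equiv), DMAP (0.2 equiv), pyridine, 50 °C
Reagents that add atoms: 3-methylbutanoyl chloride, CC(C)CC(=O)Cl
Why: DMAP-catalysed acylation with the acid chloride should esterify the hindered axial 6β-alcohol, and the trans-diaxial O6/O7 arrangement rules out silyl or acyl migration.

Step 14
Reactants: 22 15-[(tert-butyldimethylsilyl)oxy]-7α-[(triethylsilyl)oxy]labda-8,13E-dien-6β-yl 3-methylbutanoate
Product: 23 7α,15-dihydroxylabda-8,13E-dien-6β-yl 3-methylbutanoate (CNP0173680.1)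
Conditions: HF·pyridine, pyridine–THF, 0 → 23 °C
Reagents that add atoms: none
Why: Buffered fluoride cleavage of both silyl ethers should free the C7 and C15 hydroxyls while sparing the ester and the allylic alcohols (desilylation).

**Compound list**

1 | (1R,5R)-(+)-verbenone, (1R,5R)-4,6,6-trimethylbicyclo[3.1.1]hept-3-en-2-one | CC1=CC(=O)[C@@H]2C[C@H]1C2(C)C | starting material
2 | tributyl(propa-1,2-dien-1-yl)stannane | C=C=C[Sn](CCCC)(CCCC)CCCC | starting material
3 | trichlorotitanium enolate of 4 (C8–O–TiCl3, C8=C9; not isolated) | C[C@@]1(CC#C)C=C(O[Ti](Cl)(Cl)Cl)[C@@H]2C[C@H]1C2(C)C | intermediate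
4 | (1R,4R,5R)-4,6,6-trimethyl-4-(prop-2-yn-1-yl)bicyclo[3.1.1]heptan-2-one, propargyl anti to the gem-dimethyl bridge (not isolated) | C[C@@]1(CC#C)CC(=O)[C@@H]2C[C@H]1C2(C)C | intermediate
5 | (3R,4R)-4-(2-chloropropan-2-yl)-3-methyl-3-(prop-2-yn-1-yl)cyclohexan-1-one (not isolated) | O=C1C[C@@](C)(CC#C)[C@H](C(C)(C)Cl)CC1 | intermediate
6 | (4aR,8aS)-7-chloro-5,5,8a-trimethyl-3,4,4a,5,8,8a-hexahydronaphthalen-2(1H)-one | O=C1C[C@@]2(C)CC(Cl)=CC(C)(C)[C@@H]2CC1 | intermediate
7 | (4aS,8aR)-5,5,8a-trimethyloctahydronaphthalen-2(1H)-one | O=C1C[C@@]2(C)CCCC(C)(C)[C@@H]2CC1 | intermediate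
8 | (4aS,8aR)-5,5,8a-trimethyl-4a,5,6,7,8,8a-hexahydronaphthalen-2(1H)-one | O=C1C[C@@]2(C)CCCC(C)(C)[C@@H]2C=C1 | intermediate
9 | 4-bromobut-1-yne | BrCCC#C | starting material
10 | [(1E)-4-bromo-2-methylbut-1-en-1-yl]dimethylalane (not isolated) | BrCC/C(C)=C/[Al](C)C | intermediate
11 | (2E)-5-bromo-3-methylpent-2-en-1-ol | BrCC/C(C)=C/CO | intermediate
12 | {[(2E)-5-bromo-3-methylpent-2-en-1-yl]oxy}(tert-butyl)dimethylsilane | BrCC/C(C)=C/CO[Si](C)(C)C(C)(C)C | intermediate
13 | tert-butyl{[(2E)-5-iodo-3-methylpent-2-en-1-yl]oxy}dimethylsilane | ICC/C(C)=C/CO[Si](C)(C)C(C)(C)C | intermediate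
14 | lithium dienolate of 8 (C8–OLi, C8=C9, C6=C7; not isolated) | [Li]OC1=C[C@@]2(C)CCCC(C)(C)[C@@H]2C=C1 | intermediate
15 | 15-[(tert-butyldimethylsilyl)oxy]-17-norlabda-6,13E-dien-8-one (C9 epimers) | O=C1C(CC/C(C)=C/CO[Si](C)(C)C(C)(C)C)[C@@]2(C)CCCC(C)(C)[C@@H]2C=C1 | intermediate
16 | 15-[(tert-butyldimethylsilyl)oxy]labda-6,13E-dien-8-ol (C8 and C9 epimers) | CC1(O)C(CC/C(C)=C/CO[Si](C)(C)C(C)(C)C)[C@@]2(C)CCCC(C)(C)[C@@H]2C=C1 | intermediate
17 | 15-[(tert-butyldimethylsilyl)oxy]labda-7,13E-dien-6-one (C9 epimers) | CC1=CC(=O)[C@H]2C(C)(C)CCC[C@]2(C)C1CC/C(C)=C/CO[Si](C)(C)C(C)(C)C | intermediate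
18 | potassium dienolate of 17 (C6–OK, C6=C7, C8=C9; not isolated) | CC1=C(CC/C(C)=C/CO[Si](C)(C)C(C)(C)C)[C@@]2(C)CCCC(C)(C)[C@@H]2C(O[K])=C1 | intermediate
19 | 15-[(tert-butyldimethylsilyl)oxy]-7α-hydroxylabda-8,13E-dien-6-one | CC1=C(CC/C(C)=C/CO[Si](C)(C)C(C)(C)C)[C@@]2(C)CCCC(C)(C)[C@@H]2C(=O)[C@H]1O | intermediate
20 | 15-[(tert-butyldimethylsilyl)oxy]labda-8,13E-diene-6β,7α-diol | CC1=C(CC/C(C)=C/CO[Si](C)(C)C(C)(C)C)[C@@]2(C)CCCC(C)(C)[C@@H]2[C@H](O)[C@H]1O | intermediate
21 | 15-[(tert-butyldimethylsilyl)oxy]-7α-[(triethylsilyl)oxy]labda-8,13E-dien-6β-ol | CC1=C(CC/C(C)=C/CO[Si](C)(C)C(C)(C)C)[C@@]2(C)CCCC(C)(C)[C@@H]2[C@H](O)[C@H]1O[Si](CC)(CC)CC | intermediate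
22 | 15-[(tert-butyldimethylsilyl)oxy]-7α-[(triethylsilyl)oxy]labda-8,13E-dien-6β-yl 3-methylbutanoate | CC1=C(CC/C(C)=C/CO[Si](C)(C)C(C)(C)C)[C@@]2(C)CCCC(C)(C)[C@@H]2[C@H](OC(=O)CC(C)C)[C@H]1O[Si](CC)(CC)CC | intermediate
23 | 7α,15-dihydroxylabda-8,13E-dien-6β-yl 3-methylbutanoate, (5S,6S,7S,10S), CNP0173680.1 | CC1=C(CC/C(C)=C/CO)[C@@]2(C)CCCC(C)(C)[C@@H]2[C@H](OC(=O)CC(C)C)[C@H]1O | target

**Step count**

Total: 14 steps. Longest linear sequence: 11 steps (steps 1–3 and 7–14, from 1); steps 4–6 make the side-chain iodide 13.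

**Steps most likely to fail, with fallbacks**

Step 1 (Proposed new method). What may go wrong:
- competing 1,2-addition of the stannane to the carbonyl;
- opening of the cyclobutane before C10 is quaternised, which loses the facial bias;
- proton loss from C5 in the C4 cation, eroding the ring-fusion configuration;
- attack of the alkyne on the activated C8 carbonyl instead of on C4.

Fallback, known chemistry, from 1 to 7: copper-catalysed conjugate addition of but-3-enylmagnesium bromide (CuBr·SMe2, Me3SiCl, THF, −78 °C), again anti to the bridge, should give (1R,4R,5R)-4-(but-3-en-1-yl)-4,6,6-trimethylbicyclo[3.1.1]heptan-2-one F1. Acid-mediated opening of the cyclobutane (aqueous H2SO4, THF) gives the tertiary alcohol (3R,4R)-3-(but-3-en-1-yl)-4-(2-hydroxypropan-2-yl)-3-methylcyclohexan-1-one F2. Dehydration with the Burgess reagent gives (3R,4S)-3-(but-3-en-1-yl)-3-methyl-4-(prop-1-en-2-yl)cyclohexan-1-one F3. Ring-closing metathesis with the second-generation Grubbs catalyst closes ring A as (4aR,8aR)-5,8a-dimethyl-3,4,4a,7,8,8a-hexahydronaphthalen-2(1H)-one F4, forming C3–C4 as a double bond. Hydrogen-atom-transfer hydromethylation (Fe(acac)3, PhSiH3, formaldehyde benzenesulfonylhydrazone; then MeOH, 60 °C) passes through N′-[(1,4a-dimethyl-6-oxodecahydronaphthalen-1-yl)methyl]benzenesulfonohydrazide F5 and adds the second C4 methyl, rejoining the route at 7.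

Step 7. What may go wrong:
- slow SN2 at the neopentyl-type enolate carbon;
- E2 elimination of the homoallylic iodide;
- enolate equilibration followed by alkylation at C7.

Fallback, from 8 to 15: condensation of 8 with 1,1-dimethylhydrazine gives the N,N-dimethylhydrazone of 8 F6. Metalation with LiN(iPr)2 at C9 and alkylation of the more nucleophilic azaenolate with 13 gives the N,N-dimethylhydrazone of 15 F7. Hydrolysis (Cu(OAc)2, THF–H2O) returns 15.

Step 10. What may go wrong:
- deprotonation at the C17 methyl or at C5 instead of C9;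
- oxygen transfer to the γ-carbon C9;
- attack on the β-face;
- base-induced α-ketol shift of the product.

Fallback, from 16 to 20 (bypassing 17–19; it needs the 8β-hydroxy epimer of 16): hydroxyl-directed epoxidation (VO(acac)2, t-BuOOH, CH2Cl2) should give 15-[(tert-butyldimethylsilyl)oxy]-6β,7β-epoxylabd-13E-en-8β-ol F8. Dehydration of the tertiary alcohol towards C9 (SOCl2, pyridine) gives 15-[(tert-butyldimethylsilyl)oxy]-6β,7β-epoxylabda-8,13E-diene F9. Mild acid hydrolysis (PPTS, THF–H2O) opens the vinyl epoxide at the allylic C7 with inversion, trans-diaxially, to the 6β,7α-diol 20.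

Further compounds
F1 | step 1 | (1R,4R,5R)-4-(but-3-en-1-yl)-4,6,6-trimethylbicyclo[3.1.1]heptan-2-one | C[C@@]1(CCC=C)CC(=O)[C@@H]2C[C@H]1C2(C)C
F2 | step 1 | (3R,4R)-3-(but-3-en-1-yl)-4-(2-hydroxypropan-2-yl)-3-methylcyclohexan-1-one | O=C1C[C@@](C)(CCC=C)[C@H](C(C)(C)O)CC1
F3 | step 1 | (3R,4S)-3-(but-3-en-1-yl)-3-methyl-4-(prop-1-en-2-yl)cyclohexan-1-one | O=C1C[C@@](C)(CCC=C)[C@H](C(C)=C)CC1
F4 | step 1 | (4aR,8aR)-5,8a-dimethyl-3,4,4a,7,8,8a-hexahydronaphthalen-2(1H)-one | O=C1C[C@@]2(C)CCC=C(C)[C@@H]2CC1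
F5 | step 1 | N′-[(1,4a-dimethyl-6-oxodecahydronaphthalen-1-yl)methyl]benzenesulfonohydrazide (ring fusion as in 7, C1 epimers) | O=C1C[C@@]2(C)CCCC(C)(CNNS(=O)(=O)c3ccccc3)[C@@H]2CC1
F6 | step 7 | N,N-dimethylhydrazone of 8 | CN(C)N=C1C[C@@]2(C)CCCC(C)(C)[C@@H]2C=C1
F7 | step 7 | N,N-dimethylhydrazone of 15 (C9 epimers) | CN(C)N=C1C(CC/C(C)=C/CO[Si](C)(C)C(C)(C)C)[C@@]2(C)CCCC(C)(C)[C@@H]2C=C1
F8 | step 10 | 15-[(tert-butyldimethylsilyl)oxy]-6β,7β-epoxylabd-13E-en-8β-ol (C9 epimers) | C[C@@]1(O)C(CC/C(C)=C/CO[Si](C)(C)C(C)(C)C)[C@@]2(C)CCCC(C)(C)[C@@H]2[C@@H]3O[C@@H]31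
F9 | step 10 | 15-[(tert-butyldimethylsilyl)oxy]-6β,7β-epoxylabda-8,13E-diene | CC1=C(CC/C(C)=C/CO[Si](C)(C)C(C)(C)C)[C@@]2(C)CCCC(C)(C)[C@@H]2[C@@H]3O[C@@H]31
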